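**Retrosynthetic overview**

1. Numbering: C7 = catechol-bearing ether CH, C8 = lactone α-CH, C9 = lactone C=O, C7' = guaiacyl-bearing O–CH of the lactone, C8' = second ring-fusion CH, C9' = ether CH2.
2. Feature used: the γ-lactone ring C9–C8–C8'–C7'–O is a cyclobutanone C9–C8–C8'–C7' with one oxygen placed between C9 and benzylic C7'. Hence 16 ⇐ tribenzyl lactone 15 (debenzylation) ⇐ cyclobutanone 14 (Baeyer–Villiger).
3. 14 ⇐ keteniminium (2+2): C9–C8 and C7'–C8' form between the keteniminium ion from amide 9 (C9, C7') and the C8=C8' alkene of (S)-dihydrofuran 6, whose C7 centre directs the three new stereocentres.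
4. 6 ⇐ enantioselective Heck arylation of 2,3-dihydrofuran 5 with aryl triflate 4 (from aldehyde 1 via phenol 3); 9 ⇐ arylacetic acid 7 and dimethylamine.
5. Ring order: the oxygen five-membered ring C7–O–C9'–C8'–C8 first (as the dihydrofuran), the cyclobutanone second, its expansion to the γ-lactone last.

Key step: step 5

Assumption: in step 3 the phosphinooxazoline ligand is taken to induce the same sense as with simple aryl triflates ((S)-ligand to (R)-2-aryl-2,5-dihydrofuran), so the (R)-ligand is specified for (S)-6; the enantiomeric ligand would be used if the sense proved opposite.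

**Route**

Step 1
Reactants: 1 3,4-bis(benzyloxy)benzaldehyde
Product: 3 3,4-bis(benzyloxy)phenol, via 3,4-bis(benzyloxy)phenyl formate 2 (not isolated)
Conditions: mCPBA (1.3 equiv), CH2Cl2, 0 °C → rt; aq NaHCO3 wash; then K2CO3 (0.1 equiv), MeOH, rt
Reagents that add atoms: mCPBA (3-chloroperoxybenzoic acid), O=C(OO)c1cccc(Cl)c1
Why: Dakin-type Baeyer–Villiger oxidation, in which the electron-rich aryl group migrates in the peracid adduct of the aldehyde to give formate 2, and mild methanolysis then frees the phenol without touching the benzyl ethers.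

Step 2
Reactants: 3 3,4-bis(benzyloxy)phenol
Product: 4 3,4-bis(benzyloxy)phenyl trifluoromethanesulfonate
Conditions: Tf2O (1.2 equiv), pyridine (2 equiv), CH2Cl2, 0 °C
Reagents that add atoms: triflic anhydride (Tf2O), O=S(=O)(OS(=O)(=O)C(F)(F)F)C(F)(F)F
Why: O-sulfonylation of the phenol with triflic anhydride and pyridine gives the aryl triflate required for the cationic Heck pathway.

Step 3
Reactants: 4 3,4-bis(benzyloxy)phenyl trifluoromethanesulfonate; 5 2,3-dihydrofuran (4 equiv)
Product: 6 (S)-2-[3,4-bis(benzyloxy)phenyl]-2,5-dihydrofuran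
Conditions: Pd2(dba)3 (1.5 mol %), (R)-4-tert-butyl-2-[2-(diphenylphosphanyl)phenyl]-4,5-dihydrooxazole ((R)-tBu-PHOX, 6 mol %), iPr2NEt (2 equiv), THF, 70 °C
Reagents that add atoms: none
Why: Enantioselective intermolecular Mizoroki–Heck arylation, in which the cationic arylpalladium triflate complex (divalent palladium) inserts the enol-ether alkene with aryl delivery to C2, the chiral P,N-ligand setting the C7 stereocentre in this insertion, and β-hydride elimination toward C4 followed by fast alkene release keeps the double bond at C3=C4.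

Step 4
Reactants: 7 2-[4-(benzyloxy)-3-methoxyphenyl]acetic acid
Product: 9 2-[4-(benzyloxy)-3-methoxyphenyl]-N,N-dimethylacetamide, via acyl imidazole 8 (not isolated)
Conditions: CDI (1.1 equiv), THF, rt; then Me2NH (2 M in THF, 2 equiv), rt
Reagents that add atoms: dimethylamine, CNC
Why: Amide formation through the acyl imidazole, which carbonyldiimidazole forms with loss of CO2 and from which dimethylamine displaces imidazole.

Step 5
Reactants: 9 2-[4-(benzyloxy)-3-methoxyphenyl]-N,N-dimethylacetamide (1.5 equiv); 6 (S)-2-[3,4-bis(benzyloxy)phenyl]-2,5-dihydrofuran (1.0 equiv)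
Product: 14 (1R,4S,5S,7S)-7-[4-(benzyloxy)-3-methoxyphenyl]-4-[3,4-bis(benzyloxy)phenyl]-3-oxabicyclo[3.2.0]heptan-6-one, via triflyloxyiminium triflate 10 (not isolated), via keteniminium triflate 11 (not isolated), via cyclobutaniminium triflate 12 (not isolated), via cyclobutanone C7' epimers 13 (not isolated)
Conditions: 9, Tf2O (1.4 equiv), ClCH2CH2Cl, −20 °C; then 6 and 2,4,6-collidine (2.0 equiv, slow addition), −20 → 60 °C; sat. aq NaHCO3, rt; then DBU (0.1 equiv), CH2Cl2, 0 °C → rt
Reagents that add atoms: water, O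
Why: Tf2O turns amide 9 into the triflyloxyiminium salt 10, collidine removes a benzylic proton to give keteniminium ion 11, the C8=C8' alkene of 6 attacks its electrophilic sp carbon C9 and the enamine carbon C7' then closes on the cationic C8'; the closest known reaction is the keteniminium–alkene (2+2) cycloaddition of tertiary amides activated with Tf2O and a hindered pyridine, which accepts unactivated cis-alkenes including 2,5-dihydrofuran. The cyclobutane ring C9–C8–C8'–C7' is closed in an asynchronous but suprafacial (2+2) mode (C9–C8 first, then four-membered closure of the enamine carbon C7' on the C8' cation), so the cis ring fusion at C8 and C8' follows from the cis-alkene. Facial selectivity is needed and is secured by the C7 aryl group, which covers its own face of the almost flat ring, so that both bonds form anti to it and C8 and C8' are set relative to C7. Regioselectivity is needed as well and rests on a weaker bias of the substrate: positive charge should build more easily at C8', beside the C9' methylene, than at C8, beside the inductively more withdrawing C7 that carries oxygen and aryl, and the aryl-bearing terminus C7' then bonds to the carbon remote from C7. C7' is set under thermodynamic control: hydrolysis of iminium salt 12 gives ketone 13 as C7' epimers and catalytic DBU enolises it toward the more acidic benzylic C7', so that the aryl group should settle exo, trans to C9', in 14. Keeping Tf2O limiting relative to 9 and collidine in excess keeps free Tf2O and triflic acid away from the acid-labile benzylic allylic ether of 6.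

Step 6
Reactants: 14 (1R,4S,5S,7S)-7-[4-(benzyloxy)-3-methoxyphenyl]-4-[3,4-bis(benzyloxy)phenyl]-3-oxabicyclo[3.2.0]heptan-6-one
Product: 15 (3S,3aR,6S,6aS)-3-[4-(benzyloxy)-3-methoxyphenyl]-6-[3,4-bis(benzyloxy)phenyl]tetrahydro-1H,3H-furo[3,4-c]furan-1-one
Conditions: mCPBA (1.3 equiv), CH2Cl2, 0 °C
Reagents that add atoms: mCPBA (3-chloroperoxybenzoic acid), O=C(OO)c1cccc(Cl)c1
Why: Baeyer–Villiger oxidation of a strained cyclobutanone, in which the secondary benzylic C7' with its para-oxygenated aryl group migrates in preference to C8 (deactivated by the adjacent C7–O bond) and does so with retention, so oxygen enters between C9 and C7' and C7' keeps its configuration.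

Step 7
Reactants: 15 (3S,3aR,6S,6aS)-3-[4-(benzyloxy)-3-methoxyphenyl]-6-[3,4-bis(benzyloxy)phenyl]tetrahydro-1H,3H-furo[3,4-c]furan-1-one
Product: 16 (3S,3aR,6S,6aS)-6-(3,4-dihydroxyphenyl)-3-(4-hydroxy-3-methoxyphenyl)tetrahydro-1H,3H-furo[3,4-c]furan-1-one (CNP0268159.1)
Conditions: H2 (1 atm), 10% Pd/C, EtOAc–THF, rt, stopped at complete debenzylation
Reagents that add atoms: none
Why: Catalytic hydrogenolysis (O-debenzylation) of the three aryl benzyl ethers, which under neutral conditions should be much faster than cleavage of the benzylic C–O bonds of the lactone and ether rings; no stereocentre is touched.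

**Compound list**

1 | 3,4-bis(benzyloxy)benzaldehyde | O=Cc1ccc(OCc2ccccc2)c(OCc2ccccc2)c1 | starting material
2 | 3,4-bis(benzyloxy)phenyl formate | O=COc1ccc(OCc2ccccc2)c(OCc2ccccc2)c1 | intermediate
3 | 3,4-bis(benzyloxy)phenol | Oc1ccc(OCc2ccccc2)c(OCc2ccccc2)c1 | intermediate
4 | 3,4-bis(benzyloxy)phenyl trifluoromethanesulfonate | O=S(=O)(Oc1ccc(OCc2ccccc2)c(OCc2ccccc2)c1)C(F)(F)F | intermediate
5 | 2,3-dihydrofuran | C1=COCC1 | starting material
6 | (S)-2-[3,4-bis(benzyloxy)phenyl]-2,5-dihydrofuran | C1=CCO[C@@H]1c1ccc(OCc2ccccc2)c(OCc2ccccc2)c1 | intermediate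
7 | 2-[4-(benzyloxy)-3-methoxyphenyl]acetic acid | COc1cc(CC(=O)O)ccc1OCc1ccccc1 | starting material
8 | 2-[4-(benzyloxy)-3-methoxyphenyl]-1-(imidazol-1-yl)ethanone (acyl imidazole) | COc1cc(CC(=O)n2ccnc2)ccc1OCc1ccccc1 | intermediate
9 | 2-[4-(benzyloxy)-3-methoxyphenyl]-N,N-dimethylacetamide | COc1cc(CC(=O)N(C)C)ccc1OCc1ccccc1 | intermediate
10 | N-{2-[4-(benzyloxy)-3-methoxyphenyl]-1-(trifluoromethylsulfonyloxy)ethylidene}-N-methylmethanaminium triflate | COc1cc(CC(OS(=O)(=O)C(F)(F)F)=[N+](C)C)ccc1OCc1ccccc1.[O-]S(=O)(=O)C(F)(F)F | intermediate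
11 | N-{2-[4-(benzyloxy)-3-methoxyphenyl]ethenylidene}-N-methylmethanaminium triflate (keteniminium salt) | COc1cc(C=C=[N+](C)C)ccc1OCc1ccccc1.[O-]S(=O)(=O)C(F)(F)F | intermediate
12 | N-{7-[4-(benzyloxy)-3-methoxyphenyl]-4-[3,4-bis(benzyloxy)phenyl]-3-oxabicyclo[3.2.0]heptan-6-ylidene}-N-methylmethanaminium triflate (cis-fused, aryl at C4 trans to the four-membered ring, both epimers at the guaiacyl-bearing carbon) | COc1cc(C2C(=[N+](C)C)[C@H]3[C@@H]2CO[C@@H]3c2ccc(OCc3ccccc3)c(OCc3ccccc3)c2)ccc1OCc1ccccc1.[O-]S(=O)(=O)C(F)(F)F | intermediate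
13 | (1R,4S,5S)-7-[4-(benzyloxy)-3-methoxyphenyl]-4-[3,4-bis(benzyloxy)phenyl]-3-oxabicyclo[3.2.0]heptan-6-one, both epimers at C7 of the bicycle | COc1cc(C2C(=O)[C@H]3[C@@H]2CO[C@@H]3c2ccc(OCc3ccccc3)c(OCc3ccccc3)c2)ccc1OCc1ccccc1 | intermediate
14 | (1R,4S,5S,7S)-7-[4-(benzyloxy)-3-methoxyphenyl]-4-[3,4-bis(benzyloxy)phenyl]-3-oxabicyclo[3.2.0]heptan-6-one (exo aryl) | COc1cc([C@H]2C(=O)[C@H]3[C@@H]2CO[C@@H]3c2ccc(OCc3ccccc3)c(OCc3ccccc3)c2)ccc1OCc1ccccc1 | intermediate
15 | (3S,3aR,6S,6aS)-3-[4-(benzyloxy)-3-methoxyphenyl]-6-[3,4-bis(benzyloxy)phenyl]tetrahydro-1H,3H-furo[3,4-c]furan-1-one | COc1cc([C@H]2OC(=O)[C@H]3[C@@H]2CO[C@@H]3c2ccc(OCc3ccccc3)c(OCc3ccccc3)c2)ccc1OCc1ccccc1 | intermediate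
16 | (3S,3aR,6S,6aS)-6-(3,4-dihydroxyphenyl)-3-(4-hydroxy-3-methoxyphenyl)tetrahydro-1H,3H-furo[3,4-c]furan-1-one | COc1cc([C@H]2OC(=O)[C@H]3[C@@H]2CO[C@@H]3c2ccc(O)c(O)c2)ccc1O | target

**Step count**

Total: 7 steps. Longest linear sequence: 6 steps (1, 2, 3, 5, 6, 7).

**Three steps most likely to fail**

Step 5 (keteniminium (2+2)). What may go wrong:
- erosion of regiocontrol in the first C–C bond formation (C9 bonding to C8' instead of C8);
- ionisation of the benzylic allylic C7–O bond of 6 in the triflating medium;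
- acylation of the electron-rich catechol ring in competition with the alkene.

Fallback: an aldol-based assembly without cycloaddition, setting out from aldehyde 1 (used as the late electrophile) and rejoining the route at lactone 15. (S)-4-Benzyl-1,3-oxazolidin-2-one is N-acylated with 4-(tert-butoxy)-4-oxobutanoic acid (PivCl, Et3N, LiCl, THF) to the succinate imide (S)-4-benzyl-3-[4-(tert-butoxy)-4-oxobutanoyl]-1,3-oxazolidin-2-one F1. Its dibutylboron enolate (Bu2BOTf, iPr2NEt, CH2Cl2, −78 °C) should add to commercial 4-(benzyloxy)-3-methoxybenzaldehyde in an Evans syn-aldol reaction that fixes C8' and C7', giving the aldol adduct tert-butyl (3S,4S)-4-[4-(benzyloxy)-3-methoxyphenyl]-3-[(4S)-4-benzyl-2-oxo-1,3-oxazolidine-3-carbonyl]-4-hydroxybutanoate F2. Silylation (TBSOTf, 2,6-lutidine) gives the silyl ether tert-butyl (3S,4S)-4-[4-(benzyloxy)-3-methoxyphenyl]-3-[(4S)-4-benzyl-2-oxo-1,3-oxazolidine-3-carbonyl]-4-[(tert-butyldimethylsilyl)oxy]butanoate F3. LiBH4 (THF–MeOH, 0 °C) removes the auxiliary reductively to the primary alcohol tert-butyl (3R,4S)-4-[4-(benzyloxy)-3-methoxyphenyl]-4-[(tert-butyldimethylsilyl)oxy]-3-(hydroxymethyl)butanoate F4 (the new CH2OH is C9'). Catalytic NaH in THF closes it on to the tert-butyl ester to give the butyrolactone (4R)-4-{(S)-[4-(benzyloxy)-3-methoxyphenyl][(tert-butyldimethylsilyl)oxy]methyl}oxolan-2-one F5. Its lithium enolate (LDA, THF, −78 °C) should add to aldehyde 1 anti to the C8' substituent to give the aldol adduct (3S,4R)-4-{(S)-[4-(benzyloxy)-3-methoxyphenyl][(tert-butyldimethylsilyl)oxy]methyl}-3-{[3,4-bis(benzyloxy)phenyl](hydroxy)methyl}oxolan-2-one F6 (carbinol epimers at C7). CF3CO2H in CH2Cl2 then removes the silyl group, the C7' hydroxyl translactonises on to C9, and the released C9' hydroxyl captures the benzylic cation at C7 to close the ether ring. Only the cis-fused bicycle can form, and closure from the convex face should place the C7 aryl group exo, which is lactone 15.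

Step 3 (asymmetric Heck arylation). What may go wrong:
- slow oxidative addition of the electron-rich triflate, with catalyst decay before full conversion;
- migration of the double bond toward oxygen (2,3-dihydro isomer);
- insufficient enantioselectivity.

Fallback: resolution and metathesis in place of asymmetric arylation, setting out from aldehyde 1 and rejoining at dihydrofuran 6. Vinylmagnesium bromide (THF, 0 °C) gives racemic 1-[3,4-bis(benzyloxy)phenyl]prop-2-en-1-ol F7. Lipase-catalysed acetylation (immobilised Candida antarctica lipase B, vinyl acetate, MTBE, rt, run just past half conversion) should consume the (R)-enantiomer and leave (S)-1-[3,4-bis(benzyloxy)phenyl]prop-2-en-1-ol F8. O-Allylation (NaH, allyl bromide, THF–DMF, 0 °C) gives (S)-4-[1-(allyloxy)prop-2-en-1-yl]-1,2-bis(benzyloxy)benzene F9. Ring-closing metathesis with the second-generation Grubbs catalyst RuCl2(=CHPh)(PCy3)(H2IMes) (CH2Cl2, 40 °C) closes dihydrofuran 6 with loss of ethylene.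

Step 7 (hydrogenolysis). What may go wrong: over-reduction, that is, hydrogenolysis of the benzylic C7'–O bond of the lactone or the C7–O bond of the ether ring once the phenols are free.

Fallback: non-reductive Lewis-acid debenzylation, from lactone 15 directly to target 16. BCl3 with pentamethylbenzene as benzyl-cation scavenger (CH2Cl2, −78 °C) cleaves aryl benzyl ethers and cannot reduce C–O bonds; at this temperature the aryl methyl ether, the lactone and the ring C–O bonds are not expected to be attacked. This fallback makes no new compound (F0).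

Further compounds
F1 | step 5 | (S)-4-benzyl-3-[4-(tert-butoxy)-4-oxobutanoyl]-1,3-oxazolidin-2-one | CC(C)(C)OC(=O)CCC(=O)N1[C@@H](Cc2ccccc2)COC1=O
F2 | step 5 | tert-butyl (3S,4S)-4-[4-(benzyloxy)-3-methoxyphenyl]-3-[(4S)-4-benzyl-2-oxo-1,3-oxazolidine-3-carbonyl]-4-hydroxybutanoate | COc1cc([C@@H](O)[C@H](CC(=O)OC(C)(C)C)C(=O)N2[C@@H](Cc3ccccc3)COC2=O)ccc1OCc1ccccc1
F3 | step 5 | tert-butyl (3S,4S)-4-[4-(benzyloxy)-3-methoxyphenyl]-3-[(4S)-4-benzyl-2-oxo-1,3-oxazolidine-3-carbonyl]-4-[(tert-butyldimethylsilyl)oxy]butanoate | COc1cc([C@@H](O[Si](C)(C)C(C)(C)C)[C@H](CC(=O)OC(C)(C)C)C(=O)N2[C@@H](Cc3ccccc3)COC2=O)ccc1OCc1ccccc1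
F4 | step 5 | tert-butyl (3R,4S)-4-[4-(benzyloxy)-3-methoxyphenyl]-4-[(tert-butyldimethylsilyl)oxy]-3-(hydroxymethyl)butanoate | COc1cc([C@@H](O[Si](C)(C)C(C)(C)C)[C@H](CC(=O)OC(C)(C)C)CO)ccc1OCc1ccccc1
F5 | step 5 | (4R)-4-{(S)-[4-(benzyloxy)-3-methoxyphenyl][(tert-butyldimethylsilyl)oxy]methyl}oxolan-2-one | COc1cc([C@@H](O[Si](C)(C)C(C)(C)C)[C@@H]2CC(=O)OC2)ccc1OCc1ccccc1
F6 | step 5 | (3S,4R)-4-{(S)-[4-(benzyloxy)-3-methoxyphenyl][(tert-butyldimethylsilyl)oxy]methyl}-3-{[3,4-bis(benzyloxy)phenyl](hydroxy)methyl}oxolan-2-one, carbinol epimers | COc1cc([C@@H](O[Si](C)(C)C(C)(C)C)[C@H]2COC(=O)[C@@H]2C(O)c2ccc(OCc3ccccc3)c(OCc3ccccc3)c2)ccc1OCc1ccccc1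
F7 | step 3 | racemic 1-[3,4-bis(benzyloxy)phenyl]prop-2-en-1-ol | C=CC(O)c1ccc(OCc2ccccc2)c(OCc2ccccc2)c1
F8 | step 3 | (S)-1-[3,4-bis(benzyloxy)phenyl]prop-2-en-1-ol | C=C[C@H](O)c1ccc(OCc2ccccc2)c(OCc2ccccc2)c1
F9 | step 3 | (S)-4-[1-(allyloxy)prop-2-en-1-yl]-1,2-bis(benzyloxy)benzene | C=CCO[C@@H](C=C)c1ccc(OCc2ccccc2)c(OCc2ccccc2)c1
F0 | step 7 | none | none
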